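The numbers in the tables stem from a simulated flask from invented constants, noise included.

Whatever a flask did, each L ended as L, G or J, since Z at 0.01 mol% let E hold hardly any of it, and each J cost one X if the suspected step L + X → J holds. In ash, X is charged in the smaller amount, so I wrote these balances around it.

the same everywhere: L 0.016 M (fed, over 40 s); Z 0.01 mol%

| flask | X | remark | time |
|---|---|---|---|
| ochre | 0.0038 M | run made earlier; the fed solution adds 0.50 times the starting volume |  |
| violet | 0.12 M | run made earlier; the fed solution adds 0.50 times the starting volume |  |
| ash | 0.00500 M | the fed solution adds 0.50 times the starting volume | 10 min |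
| cedar | 0.0150 M | the fed solution adds 0.50 times the starting volume | 10 min |
| oak | 0.0500 M | the fed solution adds 0.50 times the starting volume | 10 min |
| maple | 0.150 M | the fed solution adds 0.50 times the starting volume | 10 min |

| run | time / min | G / % |
|---|---|---|
| ochre | 0.417 | 6 |
| ochre | 0.833 | 8 |
| ochre | 1.33 | 16 |
| ochre | 2.50 | 27 |
| ochre | 5.00 | 49 |
| violet | 0.417 | 3 |
| violet | 1.33 | 4 |
| violet | 2.50 | 5 |
| violet | 4.00 | 5 |
| violet | 5.00 | 0 |

(scatter of a reading: 2 percentage points)

- charges are per starting volume, the dose included; the dosed solution carries all of it
- what was read earlier has a scatter of 2 percentage points, one standard deviation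
- on the list of suspects stand: L + Z <-> E; E -> Z + G; L + X -> J
- "hardly changes" means that all values lie within two and a half points (for a concentration: within two and a half percent of the largest)
- percentages count the whole charge, also what has not yet gone in

- amount of G at the end, in percent of the L charged for ash, cedar, oak, maple, in this order
- the course of these numbers from the first flask to the last (falls all the way / falls, then rises / rises all the way / hardly changes / rises, then falls)

I assumed that both routes were pseudo-first-order in L, which ochre's scattered line allows. G and J then grow in the ratio X*/X, and with X₀ the charge of X, the integral is G = X* ln(X₀/X), all on the starting-volume scale. Violet's plateau read 4.67 %, with the last reading, 0 %, set aside as low. So X*, the break-even concentration of X at which G and J form equally fast, read 0.00549 M.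

I ran ash in slow motion. During the 40 s feed, with X taken at its charge, the rule had G forming 1.10 times as fast as J. Later, as X fell, the rule's ratio climbed, to 6.59 with 16.7 % of X left. For the end I went to ochre: its 49 % of G at 5.00 min implied, through the rule and the balance, 32.9 % of L left, so L decayed at 0.238 min⁻¹. That left 10.0 % of L in ash at 10 min. With 16.7 % of X left, the rule gave 61.5 % of G and the balance 63.9 %; with 14.3 % left, they gave 66.8 % and 63.2 %. They cross between these, so I took about 63.5 % for ash.

For cedar, reckoning as if no L stood at 10 min, 33.3 % of X left gave 37.7 % by the rule and 37.5 % by the balance. Two passes through the same pair gave 11.2 % for oak and 3.71 % for maple.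

The forecast differed from this reckoning at ash, cedar and oak. It read ochre's line as “so the enzyme is saturated” and gave 69 %, 20 %, 6.5 % and 4 %, a course that falls all the way.

The flasks gave 62.1 %, 37.6 %, 12.4 % and 4.21 %, a course that falls all the way.

    L + Z ⇌ E (K = 29.0 M⁻¹, k = 9.30 × 10⁵ M⁻¹ s⁻¹)
    E → Z + G (k = 100 s⁻¹)
    L + X → J (k = 0.690 M⁻¹ s⁻¹)

In ash at 3.15 min, E fell back 320 times faster than it went on. At 3.00 min, Z, the resting state, held 86.2 % of the catalyst against 13.8 % for E. With 13.9 % of X left in ash at 100 min, the rule with the read X* gives 67.8 % of G beside the flask's 73.1 %. With 35.1 % of X left in cedar at 100 min, it gives 36.0 % beside the flask's 39.1 %.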